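The runs are calculated with constants of no real substance; noise was put on by code.

- Count the amounts in the violet run at 90.0 s: of the substrate charged, 59.0% stands as product and 0.3% as substrate, and I book the remaining 40.7% as homo dimer, with any intermediate still present counted in it.

- violet: substrate 2 mM; run made earlier
- flask: substrate 1.0 mM; time 15 min

- violet (time / s: substrate / %, product / %): 10.0: 35.9, 12.0; 15.0: 25.0, 19.6; 25.0: 14.1, 33.5; 50.0: 4.9, 51.5; 90.0: 0.3, 59.0

(scatter of a reading: 0.3 percentage points)

- percent here means substrate units held: one homo dimer counts as two
- what was read earlier has a scatter of 0.3 percentage points, one standard deviation
- on the list of suspects stand: substrate <-> intermediate; 2 substrate -> homo dimer; intermediate -> product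
- the reaction counts as stopped when no species that holds the substrate changes by six tenths of a point or more over the second half of the time

- why nothing more happens at 15 min, or that something still does (all of the substrate has reacted / forward and back rates have come level / it is still moving)
- conversion of substrate at 15 min
- amount of product at 15 min, in percent of the substrate charged

- The flask looks nearly the same as the violet run, with 1.0 mM of substrate against 2 mM, and I expect the two to agree on conversion and part on product.
- Between 25.0 s and 50.0 s, violet substrate falls with a lifetime of 23.7 s. The asked 15 min is far longer than that, and the violet readings show no plateau, so I expect the substrate in the flask to have reacted completely.
- On the list of suspects, homo dimer formation goes with the square of the substrate and the route to product with its first power, so I expect that ratio to be higher in the violet run than in the flask.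
- The violet run reads 0.345 /mM; call this the split per millimolar, the homo dimer share over the product share per unit of charge, a selectivity factor.
- If the split holds at both charges and the substrate ends up as these two species, the product share is one divided by one plus split times charge. My reckoning for the flask, at half the violet charge, gives 74.4%, higher than the violet reading.
- The forecast says all of the substrate has reacted, with conversion 100% (from 99.5% to 100%) and product 74% (from 70% to 78%), on the ground that “Halving the charge halves the dimer term”.
- The flask gives this result: all of the substrate has reacted, with conversion 100% and product 74.5%.

    substrate ⇌ intermediate (K = 3.00, k = 0.0620 /s)
    2 substrate → homo dimer (k = 20.0 /M/s)
    intermediate → product (k = 0.0750 /s)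

- By 7.50 min the flask already holds 74.5% product and 25.5% homo dimer, with substrate at 0%. The split gave 74.4% for this flask. Applied to the neighbour flask, with 2.5 mM of substrate and the same time, it gives 53.7% product, while the neighbour flask holds 56.2%.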